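## Retrosynthetic overview

1. Target 24 ⇐ bis(allyl ether) aldehyde 23 (final deallylation) ⇐ alcohol 22 ⇐ benzofuran-3-carboxylate 21 (3-CO2Me → 3-CH2OH → 3-CHO).
2. Benzofuran 21 ⇐ β-keto ester 18 by MOM removal and cyclodehydration (phenol O onto the aryl ketone). The furan ring is the only ring that is made; both benzene rings are bought.
3. 18 ⇐ crossed Claisen condensation of the lithium enolate of arylacetate 12 with aroyl chloride 16. This forms the future C2–C3 bond and joins the two aromatic fragments.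
4. 12 ⇐ 2-hydroxy-4-methoxybenzaldehyde 1 (MOM, Wittig, hydroboration, TBS, directed ortho-lithiation/prenylation between the two oxygens, oxidation, esterification); 16 ⇐ 2,4-dihydroxybenzoic acid 13.

Assumption: erypoegin F has no stereocentre, and its only non-aromatic C=C carries two identical methyl groups, so the "single enantiomer" is simply the achiral compound drawn and no stereocontrol is needed.

Abbreviations: allyl = prop-2-en-1-yl; prenyl = 3-methylbut-2-en-1-yl; MOM = methoxymethyl; TBS = tert-butyldimethylsilyl.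

## Route

Step 1
Reactants: 1 2-hydroxy-4-methoxybenzaldehyde
Product: 2 4-methoxy-2-(methoxymethoxy)benzaldehyde
Conditions: MOMCl (1.5 equiv), K2CO3 (3 equiv), acetone, 0 °C to rt
Reagents that add atoms: chloromethyl methyl ether (MOMCl), COCCl
Why: Williamson-type O-alkylation of the phenoxide gives the MOM ether, which protects the future furan oxygen and later serves as the ortho-directing group.

Step 2
Reactants: 2 4-methoxy-2-(methoxymethoxy)benzaldehyde
Product: 3 1-ethenyl-4-methoxy-2-(methoxymethoxy)benzene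
Conditions: Ph3PCH3Br (1.3 equiv), KOtBu (1.25 equiv), THF, 0 °C; then 2, 0 °C to rt
Reagents that add atoms: methyltriphenylphosphonium bromide, C[P+](c1ccccc1)(c1ccccc1)c1ccccc1.[Br-]
Why: Wittig methylenation of a non-enolisable aryl aldehyde with the unstabilised ylide is dependable and leaves the base-stable MOM ether untouched.

Step 3
Reactants: 3 1-ethenyl-4-methoxy-2-(methoxymethoxy)benzene
Product: 5 2-[4-methoxy-2-(methoxymethoxy)phenyl]ethan-1-ol, via B-alkyl-9-BBN adduct 4 (not isolated)
Conditions: 9-BBN (0.5 M in THF, 1.3 equiv), 0 °C to rt; then 3 M aq. NaOH, 30% H2O2, 0 °C to rt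
Reagents that add atoms: hydrogen peroxide, OO
Why: Brown hydroboration–oxidation with the bulky 9-BBN places boron on the terminal carbon (anti-Markovnikov) and alkaline peroxide replaces boron by OH with no other group affected.

Step 4
Reactants: 5 2-[4-methoxy-2-(methoxymethoxy)phenyl]ethan-1-ol
Product: 6 tert-butyl{2-[4-methoxy-2-(methoxymethoxy)phenyl]ethoxy}dimethylsilane
Conditions: TBSCl (1.2 equiv), imidazole (2 equiv), CH2Cl2, rt
Reagents that add atoms: tert-butyldimethylsilyl chloride, CC(C)(C)[Si](C)(C)Cl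
Why: Imidazole-promoted silylation of the primary alcohol masks the acidic OH before the organolithium step.

Step 5
Reactants: 6 tert-butyl{2-[4-methoxy-2-(methoxymethoxy)phenyl]ethoxy}dimethylsilane
Product: 8 tert-butyl{2-[4-methoxy-2-(methoxymethoxy)-3-prenylphenyl]ethoxy}dimethylsilane, via aryllithium 7 (not isolated)
Conditions: n-BuLi (1.2 equiv), THF, 0 °C to rt, 1.5 h; then CuI (10 mol %), prenyl bromide (1.5 equiv), −78 °C to rt
Reagents that add atoms: 1-bromo-3-methylbut-2-ene (prenyl bromide), CC(C)=CCBr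
Why: Directed ortho-metalation removes the most acidic ring proton, the one flanked by OMOM and OMe, and copper-catalysed allylic substitution of the aryllithium on prenyl bromide gives the linear (SN2) prenyl arene.

Step 6
Reactants: 8 tert-butyl{2-[4-methoxy-2-(methoxymethoxy)-3-prenylphenyl]ethoxy}dimethylsilane
Product: 9 2-[4-methoxy-2-(methoxymethoxy)-3-prenylphenyl]ethan-1-ol
Conditions: Bu4NF (1.2 equiv), THF, 0 °C to rt
Reagents that add atoms: none
Why: Fluoride-mediated desilylation, driven by the strong Si–F bond, frees the primary alcohol without touching the MOM acetal or the prenyl alkene.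

Step 7
Reactants: 9 2-[4-methoxy-2-(methoxymethoxy)-3-prenylphenyl]ethan-1-ol
Product: 11 2-[4-methoxy-2-(methoxymethoxy)-3-prenylphenyl]acetic acid, via arylacetaldehyde 10 (not isolated)
Conditions: 2,2,6,6-tetramethylpiperidin-1-oxyl (0.2 equiv), PhI(OAc)2 (2.5 equiv), MeCN–H2O 1:1, rt
Reagents that add atoms: water, O
Why: Nitroxyl-catalysed (oxoammonium) oxidation with PhI(OAc)2 as terminal oxidant takes the primary alcohol through the aldehyde hydrate to the acid under near-neutral conditions that spare the prenyl alkene, the MOM acetal and the electron-rich ring.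

Step 8
Reactants: 11 2-[4-methoxy-2-(methoxymethoxy)-3-prenylphenyl]acetic acid
Product: 12 methyl 2-[4-methoxy-2-(methoxymethoxy)-3-prenylphenyl]acetate
Conditions: MeI (1.5 equiv), K2CO3 (2 equiv), DMF, rt
Reagents that add atoms: iodomethane, CI
Why: SN2 O-methylation of the carboxylate gives the ester, and K2CO3 is too weak to enolise it, so no C-methylation occurs.

Step 9
Reactants: 13 2,4-dihydroxybenzoic acid
Product: 14 allyl 2,4-bis(allyloxy)benzoate
Conditions: allyl bromide (3.6 equiv), K2CO3 (4 equiv), DMF, 60 °C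
Reagents that add atoms: allyl bromide (3-bromoprop-1-ene), C=CCBr
Why: Exhaustive Williamson alkylation allylates both phenols and the carboxylate; allyl ethers are chosen because they survive base, acid, hydride and MnO2 and come off at the end under neutral palladium catalysis.

Step 10
Reactants: 14 allyl 2,4-bis(allyloxy)benzoate
Product: 15 2,4-bis(allyloxy)benzoic acid
Conditions: 2 M aq. NaOH (3 equiv), MeOH–THF, 60 °C; then 1 M HCl to pH 2
Reagents that add atoms: sodium hydroxide, [Na+].[OH-]
Why: Saponification (acyl–oxygen cleavage by hydroxide) removes only the ester allyl group, as aryl allyl ethers are inert to aqueous base.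

Step 11
Reactants: 15 2,4-bis(allyloxy)benzoic acid
Product: 16 2,4-bis(allyloxy)benzoyl chloride
Conditions: (COCl)2 (1.5 equiv), DMF (HCONMe2, cat.), CH2Cl2, 0 °C to rt; evaporate, use crude
Reagents that add atoms: oxalyl chloride, O=C(Cl)C(=O)Cl
Why: Acid chloride formation through the Vilsmeier-type chloroiminium catalyst is clean, with only gaseous by-products, and supplies a non-enolisable acyl donor.

Step 12
Reactants: 12 methyl 2-[4-methoxy-2-(methoxymethoxy)-3-prenylphenyl]acetate; 16 2,4-bis(allyloxy)benzoyl chloride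
Product: 18 methyl 3-[2,4-bis(allyloxy)phenyl]-2-[4-methoxy-2-(methoxymethoxy)-3-prenylphenyl]-3-oxopropanoate, via lithium ester enolate 17 (not isolated)
Conditions: LiN(SiMe3)2 (2.2 equiv), THF, −78 °C, 45 min; then 16 (1.0 equiv) in THF, −78 to 0 °C; sat. aq. NH4Cl
Reagents that add atoms: none
Why: Crossed Claisen condensation, in which the preformed lithium ester enolate is C-acylated by the non-enolisable aroyl chloride and the second equivalent of base deprotonates the β-keto ester to make the step irreversible; the new α-stereocentre is racemic and irrelevant because step 13 makes that carbon sp2.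

Step 13
Reactants: 18 methyl 3-[2,4-bis(allyloxy)phenyl]-2-[4-methoxy-2-(methoxymethoxy)-3-prenylphenyl]-3-oxopropanoate
Product: 21 methyl 2-[2,4-bis(allyloxy)phenyl]-6-methoxy-7-prenyl-1-benzofuran-3-carboxylate, via free phenol 19 (not isolated), via cyclic hemiketal 20 (not isolated)
Conditions: HCl (ca. 1 M in MeOH, from AcCl/MeOH), MeOH–THF 3:1, 45 °C; NaHCO3 quench
Reagents that add atoms: none
Why: Acid-catalysed acetal exchange removes the MOM group, the freed phenol adds 5-exo-trig to the aryl ketone and the hemiketal loses water irreversibly to the aromatic benzofuran (cyclodehydration), while any lactone formed at the ester reopens in acidic methanol and the allyl-capped 2′-oxygen cannot compete.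

Step 14
Reactants: 21 methyl 2-[2,4-bis(allyloxy)phenyl]-6-methoxy-7-prenyl-1-benzofuran-3-carboxylate
Product: 22 {2-[2,4-bis(allyloxy)phenyl]-6-methoxy-7-prenyl-1-benzofuran-3-yl}methanol
Conditions: i-Bu2AlH (3 equiv), CH2Cl2, −78 to 0 °C; aq. potassium sodium tartrate
Reagents that add atoms: none
Why: Full hydride reduction of the ester to the primary alcohol is more dependable than a partial reduction to the aldehyde, and i-Bu2AlH leaves aryl allyl ethers and the isolated prenyl alkene alone at these temperatures.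

Step 15
Reactants: 22 {2-[2,4-bis(allyloxy)phenyl]-6-methoxy-7-prenyl-1-benzofuran-3-yl}methanol
Product: 23 2-[2,4-bis(allyloxy)phenyl]-6-methoxy-7-prenyl-1-benzofuran-3-carbaldehyde
Conditions: activated MnO2 (15 equiv), CH2Cl2, rt
Reagents that add atoms: none
Why: MnO2 oxidation is selective for benzylic-type (hetero)aryl carbinols and stops at the aldehyde without touching the alkenes.

Step 16
Reactants: 23 2-[2,4-bis(allyloxy)phenyl]-6-methoxy-7-prenyl-1-benzofuran-3-carbaldehyde
Product: 24 erypoegin F, 2-(2,4-dihydroxyphenyl)-6-methoxy-7-prenyl-1-benzofuran-3-carbaldehyde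
Conditions: Pd(PPh3)4 (5 mol %), morpholine (10 equiv), degassed THF, rt; dilute aq. citric acid work-up
Reagents that add atoms: none
Why: Tsuji–Trost-type deallylation, in which the zerovalent palladium complex ionises each aryl allyl ether to a π-allyl palladium species and a phenoxide and morpholine captures the allyl group; the C-prenyl group and the aryl methyl ether cannot ionise and stay intact.

## Compound list

1 | 2-hydroxy-4-methoxybenzaldehyde | COc1ccc(C=O)c(O)c1 | starting material
2 | 4-methoxy-2-(methoxymethoxy)benzaldehyde | COCOc1cc(OC)ccc1C=O | intermediate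
3 | 1-ethenyl-4-methoxy-2-(methoxymethoxy)benzene | COCOc1cc(OC)ccc1C=C | intermediate
4 | 9-{2-[4-methoxy-2-(methoxymethoxy)phenyl]ethyl}-9-borabicyclo[3.3.1]nonane (formed in the flask, not isolated) | COCOc1cc(OC)ccc1CCB1C2CCCC1CCC2 | intermediate
5 | 2-[4-methoxy-2-(methoxymethoxy)phenyl]ethan-1-ol | COCOc1cc(OC)ccc1CCO | intermediate
6 | tert-butyl{2-[4-methoxy-2-(methoxymethoxy)phenyl]ethoxy}dimethylsilane | COCOc1cc(OC)ccc1CCO[Si](C)(C)C(C)(C)C | intermediate
7 | {3-[2-(tert-butyldimethylsilyloxy)ethyl]-6-methoxy-2-(methoxymethoxy)phenyl}lithium (formed in the flask, not isolated) | [Li]c1c(OC)ccc(CCO[Si](C)(C)C(C)(C)C)c1OCOC | intermediate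
8 | tert-butyl{2-[4-methoxy-2-(methoxymethoxy)-3-(3-methylbut-2-en-1-yl)phenyl]ethoxy}dimethylsilane | COCOc1c(CCO[Si](C)(C)C(C)(C)C)ccc(OC)c1CC=C(C)C | intermediate
9 | 2-[4-methoxy-2-(methoxymethoxy)-3-(3-methylbut-2-en-1-yl)phenyl]ethan-1-ol | COCOc1c(CCO)ccc(OC)c1CC=C(C)C | intermediate
10 | 2-[4-methoxy-2-(methoxymethoxy)-3-(3-methylbut-2-en-1-yl)phenyl]acetaldehyde (formed in the flask, not isolated) | COCOc1c(CC=O)ccc(OC)c1CC=C(C)C | intermediate
11 | 2-[4-methoxy-2-(methoxymethoxy)-3-(3-methylbut-2-en-1-yl)phenyl]acetic acid | COCOc1c(CC(=O)O)ccc(OC)c1CC=C(C)C | intermediate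
12 | methyl 2-[4-methoxy-2-(methoxymethoxy)-3-(3-methylbut-2-en-1-yl)phenyl]acetate | COCOc1c(CC(=O)OC)ccc(OC)c1CC=C(C)C | intermediate
13 | 2,4-dihydroxybenzoic acid | OC(=O)c1ccc(O)cc1O | starting material
14 | prop-2-en-1-yl 2,4-bis(prop-2-en-1-yloxy)benzoate | C=CCOC(=O)c1ccc(OCC=C)cc1OCC=C | intermediate
15 | 2,4-bis(prop-2-en-1-yloxy)benzoic acid | OC(=O)c1ccc(OCC=C)cc1OCC=C | intermediate
16 | 2,4-bis(prop-2-en-1-yloxy)benzoyl chloride | ClC(=O)c1ccc(OCC=C)cc1OCC=C | intermediate
17 | lithium enolate of 12, lithium 1-methoxy-2-[4-methoxy-2-(methoxymethoxy)-3-(3-methylbut-2-en-1-yl)phenyl]ethen-1-olate (formed in the flask, not isolated) | [Li]OC(OC)=Cc1ccc(OC)c(CC=C(C)C)c1OCOC | intermediate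
18 | methyl 3-[2,4-bis(prop-2-en-1-yloxy)phenyl]-2-[4-methoxy-2-(methoxymethoxy)-3-(3-methylbut-2-en-1-yl)phenyl]-3-oxopropanoate (racemic, keto/enol mixture) | COC(=O)C(C(=O)c1ccc(OCC=C)cc1OCC=C)c1ccc(OC)c(CC=C(C)C)c1OCOC | intermediate
19 | methyl 3-[2,4-bis(prop-2-en-1-yloxy)phenyl]-2-[2-hydroxy-4-methoxy-3-(3-methylbut-2-en-1-yl)phenyl]-3-oxopropanoate (racemic; formed in the flask, not isolated) | COC(=O)C(C(=O)c1ccc(OCC=C)cc1OCC=C)c1ccc(OC)c(CC=C(C)C)c1O | intermediate
20 | methyl 2-[2,4-bis(prop-2-en-1-yloxy)phenyl]-2-hydroxy-6-methoxy-7-(3-methylbut-2-en-1-yl)-2,3-dihydro-1-benzofuran-3-carboxylate (racemic diastereomer mixture; formed in the flask, not isolated) | COC(=O)C1c2ccc(OC)c(CC=C(C)C)c2OC1(O)c1ccc(OCC=C)cc1OCC=C | intermediate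
21 | methyl 2-[2,4-bis(prop-2-en-1-yloxy)phenyl]-6-methoxy-7-(3-methylbut-2-en-1-yl)-1-benzofuran-3-carboxylate | COC(=O)c1c(-c2ccc(OCC=C)cc2OCC=C)oc2c(CC=C(C)C)c(OC)ccc12 | intermediate
22 | {2-[2,4-bis(prop-2-en-1-yloxy)phenyl]-6-methoxy-7-(3-methylbut-2-en-1-yl)-1-benzofuran-3-yl}methanol | OCc1c(-c2ccc(OCC=C)cc2OCC=C)oc2c(CC=C(C)C)c(OC)ccc12 | intermediate
23 | 2-[2,4-bis(prop-2-en-1-yloxy)phenyl]-6-methoxy-7-(3-methylbut-2-en-1-yl)-1-benzofuran-3-carbaldehyde | O=Cc1c(-c2ccc(OCC=C)cc2OCC=C)oc2c(CC=C(C)C)c(OC)ccc12 | intermediate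
24 | erypoegin F, 2-(2,4-dihydroxyphenyl)-6-methoxy-7-(3-methylbut-2-en-1-yl)-1-benzofuran-3-carbaldehyde (achiral) | COc1ccc2c(C=O)c(-c3ccc(O)cc3O)oc2c1CC=C(C)C | target

## Step count and weak points

Total steps: 16. Longest linear sequence: 13 steps (steps 1–8 and 12–16, from 1 to 24); the aroyl chloride branch is 3 steps (9–11).

Step 12 (crossed Claisen condensation). The hindered, electron-rich aroyl chloride may react sluggishly or give O-acylation and double acylation. The fallback sets out from 12 and comes back at 18, and makes the same bond by an aldol addition. Enolate 17 (from 12 and LiN(SiMe3)2, 1.1 equiv, THF, −78 °C) is added to 2,4-bis(prop-2-en-1-yloxy)benzaldehyde F1, which is made in one step from commercial 2,4-dihydroxybenzaldehyde with allyl bromide and K2CO3 in DMF at 60 °C. This gives the β-hydroxy ester methyl 3-[2,4-bis(prop-2-en-1-yloxy)phenyl]-3-hydroxy-2-[4-methoxy-2-(methoxymethoxy)-3-(3-methylbut-2-en-1-yl)phenyl]propanoate F2 as a diastereomer mixture. Dess–Martin periodinane with NaHCO3 in CH2Cl2 at rt then oxidises both diastereomers of F2 to 18.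

Step 13 (MOM removal and cyclodehydration). The ketone is hindered and deactivated by the dialkoxyaryl group, so ring closure may need acid strong enough to add to the prenyl alkene or to close the transient ortho-prenylphenol 19 to a chroman. The fallback sets out from 18 and comes back at 23; it removes the ester before cyclisation and puts the C3 carbon back by formylation.
- LiCl in DMSO–H2O at 120 °C (Krapcho demethoxycarbonylation) gives the deoxybenzoin 1-[2,4-bis(prop-2-en-1-yloxy)phenyl]-2-[4-methoxy-2-(methoxymethoxy)-3-(3-methylbut-2-en-1-yl)phenyl]ethan-1-one F3.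
- ZnBr2 and n-PrSH in CH2Cl2 at 0 °C remove the MOM group without protic acid to give the hydroxy ketone 1-[2,4-bis(prop-2-en-1-yloxy)phenyl]-2-[2-hydroxy-4-methoxy-3-(3-methylbut-2-en-1-yl)phenyl]ethan-1-one F4, which is not isolated.
- As an unhindered benzyl ketone with no competing ester, it cyclodehydrates with pyridinium p-toluenesulfonate (cat.) in toluene at 60 °C to 2-[2,4-bis(prop-2-en-1-yloxy)phenyl]-6-methoxy-7-(3-methylbut-2-en-1-yl)-1-benzofuran F5.
- Vilsmeier–Haack formylation (POCl3, DMF, 0 to 50 °C; aq. NaOAc) at C3, the enol-ether β-carbon, gives 23, which also makes steps 14 and 15 unnecessary.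

Step 16 (final deallylation). The aldehyde in 23 can be tied up by the amine scavenger, and the electron-rich hydroxy aldehyde product may degrade under the palladium conditions. The fallback sets out from 21 and comes back at 24; it deallylates before the aldehyde exists and reaches the aldehyde oxidation level by half-reduction of a lactone.
- Pd(PPh3)4 (5 mol %) and morpholine in THF at rt convert 21 into methyl 2-(2,4-dihydroxyphenyl)-6-methoxy-7-(3-methylbut-2-en-1-yl)-1-benzofuran-3-carboxylate F6.
- 1,8-Diazabicyclo[5.4.0]undec-7-ene (cat.) in toluene at 80 °C closes the 2′-OH onto the ester to give the coumestan 3-hydroxy-9-methoxy-10-(3-methylbut-2-en-1-yl)-6H-[1]benzofuro[3,2-c]chromen-6-one F7.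
- i-Bu2AlH (3.5 equiv, the first equivalent being consumed by the phenol) in CH2Cl2–THF at −78 °C reduces the lactone to the lactol 9-methoxy-10-(3-methylbut-2-en-1-yl)-6H-[1]benzofuro[3,2-c]chromene-3,6-diol F8.
- F8 is the ring-closed tautomer of the target and opens on work-up to the conjugated hydroxy aldehyde 24.

## Further compounds

F1 | step 12 | 2,4-bis(prop-2-en-1-yloxy)benzaldehyde | C=CCOc1ccc(C=O)c(OCC=C)c1
F2 | step 12 | methyl 3-[2,4-bis(prop-2-en-1-yloxy)phenyl]-3-hydroxy-2-[4-methoxy-2-(methoxymethoxy)-3-(3-methylbut-2-en-1-yl)phenyl]propanoate (racemic diastereomer mixture) | COC(=O)C(C(O)c1ccc(OCC=C)cc1OCC=C)c1ccc(OC)c(CC=C(C)C)c1OCOC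
F3 | step 13 | 1-[2,4-bis(prop-2-en-1-yloxy)phenyl]-2-[4-methoxy-2-(methoxymethoxy)-3-(3-methylbut-2-en-1-yl)phenyl]ethan-1-one | O=C(Cc1ccc(OC)c(CC=C(C)C)c1OCOC)c1ccc(OCC=C)cc1OCC=C
F4 | step 13 | 1-[2,4-bis(prop-2-en-1-yloxy)phenyl]-2-[2-hydroxy-4-methoxy-3-(3-methylbut-2-en-1-yl)phenyl]ethan-1-one | O=C(Cc1ccc(OC)c(CC=C(C)C)c1O)c1ccc(OCC=C)cc1OCC=C
F5 | step 13 | 2-[2,4-bis(prop-2-en-1-yloxy)phenyl]-6-methoxy-7-(3-methylbut-2-en-1-yl)-1-benzofuran | C=CCOc1ccc(-c2cc3ccc(OC)c(CC=C(C)C)c3o2)c(OCC=C)c1
F6 | step 16 | methyl 2-(2,4-dihydroxyphenyl)-6-methoxy-7-(3-methylbut-2-en-1-yl)-1-benzofuran-3-carboxylate | COC(=O)c1c(-c2ccc(O)cc2O)oc2c(CC=C(C)C)c(OC)ccc12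
F7 | step 16 | 3-hydroxy-9-methoxy-10-(3-methylbut-2-en-1-yl)-6H-[1]benzofuro[3,2-c]chromen-6-one | O=c1oc2cc(O)ccc2c2oc3c(CC=C(C)C)c(OC)ccc3c12
F8 | step 16 | 9-methoxy-10-(3-methylbut-2-en-1-yl)-6H-[1]benzofuro[3,2-c]chromene-3,6-diol (racemic lactol) | OC1Oc2cc(O)ccc2-c2oc3c(CC=C(C)C)c(OC)ccc3c12
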